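## Analysis of the target

Lehualide K (13) is an achiral, constitutionally symmetric dimer. Two fully substituted 2H‑pyran‑2‑one rings (C2 lactone carbonyl, C3–OMe, C4–OMe, C5–CH3, C6–alkyl) are joined through their C6 substituents by ten methylenes, an S–S bond and ten more methylenes. There is no stereocentre and no stereogenic double bond, so nothing has to be set or guarded against epimerisation. Two groups are sensitive: the dialkyl disulfide, which hydrides, phosphines, thiolates, carbanions and low‑valent metals cleave and which deactivates palladium catalysts, and the 2‑pyranone, an electrophilic lactone that strong oxygen, nitrogen or sulfur nucleophiles open at C2 or attack at C6. The first difficulty is to build a tetrasubstituted pyranone with oxygen at C3 and C4 and carbon at C5 and C6 so that it ends as the 4‑methoxy‑2‑pyranone and not as the isomeric 2‑methoxy‑4‑pyranone. The second is that sulfur nucleophiles must be kept away from the finished ring, and the third is that every operation must succeed at both ends of one molecule. The plan rests on one feature: C6 of each ring, its ten methylenes and its sulfur are, atom for atom, 11‑mercaptoundecanoic acid (1), with the carboxyl carbon as C6. The disulfide diacid 2 can therefore serve as the core, and the rest of each ring (C2–C5, the C3 oxygen and the C5 methyl) is the five‑carbon 2‑methoxy‑3‑oxopentanoate unit of ketoester 6.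

## Retrosynthetic reasoning

**13 ⇒ 12 (two O–CH3 bonds at C4).** The C4 oxygen of each ring is cut from its methyl group first. A pyranone made by lactonisation of a 3,5‑dioxo ester is born with a free, acidic 4‑hydroxyl, so its methylation is the natural last step. It touches neither the disulfide nor the lactone. The forward reaction has to methylate the C4 oxygen of bis(hydroxypyranone) 12 and not the lactone carbonyl oxygen, at both ends.

**12 ⇒ 11 (two O1–C2 lactone bonds).** Opening both lactones gives the bis(3,5‑dioxo ester) 11. In 11 the C5 ketone oxygen becomes O1 and the ester carbon becomes C2. This is the polyketide‑type retron of a 4‑hydroxy‑2‑pyranone. The forward step is a base‑mediated enol lactonisation that must close through oxygen, not through the C6 carbanion.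

**11 ⇒ 3 + two 9 (two C5–C6 bonds; key disconnection).** Cutting between the C5 carbonyl and the first chain carbon (the former carboxyl carbon) releases the symmetric diacid dichloride 3 and two molecules of the bis(silyloxy)diene 9, a neutral equivalent of the dianion of 6. The cut is made here because it is the only one that leaves the whole sulfur chain as a single bought building block and lets both rings grow at once. A free dianion would attack the S–S bond, so the nucleophile is taken as the silyl diene, which reacts under Lewis‑acid conditions and leaves a disulfide alone. The forward step must join the terminal carbon of 9 to each acyl chloride carbon, twice.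

**3 ⇒ 2 ⇒ two 1 (C–Cl, then S–S).** The dichloride 3 comes from diacid 2, and 2 from two molecules of thiol 1 by mild oxidative coupling. Forming the disulfide first turns the thiol into an inert group. No thiol or thiolate exists anywhere later in the route.

**9 ⇒ 8 ⇒ 6 + 7 (two O–Si bonds).** Diene 9 is the double enol silane of ketoester 6. It is reached by silylating the ketone enol with chlorotrimethylsilane 7 to give 8, then deprotonating the ethyl CH2 and silylating the ester oxygen with 7 again. The C3 methoxy group and the C5 methyl group of the ring are both already present in 6.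

**6 ⇒ 4 + 5 (C–C bond between the methoxy‑bearing carbon and the ketone).** A crossed Claisen disconnection gives methyl methoxyacetate 4 as the enolate component and propionyl chloride 5 as the acyl donor, both bulk chemicals.

## Alternatives that were turned down

Alternative 1: allenylstannane Stille coupling with lactonisation in the same pot.
- Disconnection: C4–C5 and O1–C6 of the ring, on a monomer whose chain ends in a silyl ether.
- Forward key step: Pd(OAc)2, PPh3 and Bu4NBr couple (E)‑3‑iodo‑2,3‑dimethoxyacrylic acid (A2) with allenylstannane A3 to form C4–C5. The carboxylate of the coupled vinylallene then adds to the central allene carbon to form O1–C6, giving pyranone silyl ether A1.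
- For it: the fully substituted ring is made in one operation with both methoxy groups already in place. No late methylation has to choose between the two pyranone oxygens. On this point it is stronger than the chosen route.
- Against it: A2 carries iodine on a carbon that also bears a methoxy group. That is the enol ether of an acyl iodide, hard to prepare and prone to hydrolysis. A3 needs its own multistep synthesis and brings stoichiometric tin. Sulfur cannot be present during palladium catalysis, so after A1 the silyl ether must be cleaved, the oxygen activated, sulfur brought in with a sulfur nucleophile that can also open the pyranone, and the thiol oxidised.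
- Comparison: the symmetry is used only in the last step, and the sequence is clearly longer. The chosen strategy offers, in place of the pre‑installed 4‑methoxy group, a metal‑free eight‑step route in which sulfur is present from the first step as an inert disulfide.

Alternative 2: Dieckmann closure of a Z enol methoxyacetate.
- Disconnection: C3–C4 of the ring, and one step earlier the O1–C2 ester bond.
- Forward key step: LiN(SiMe3)2 deprotonates the methoxyacetate CH2 of the Z enol ester A5. The enolate carbon attacks the neighbouring methyl ester in a 6‑exo‑trig closure and expels methoxide, giving the S‑trityl hydroxypyranone A4.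
- For it: the ring closure is intramolecular, so its regiochemistry is fixed by connectivity. This is stronger than an intermolecular acylation that must distinguish two carbons and an oxygen of a diene. The trityl thioether is stable to the base.
- Against it: A5 must be made as the Z isomer by O‑acylation of the 2‑methyl β‑keto ester A6. C‑acylation and the E isomer, which cannot cyclise, compete. The enolate of an enol ester can also fragment to a ketene and the enolate of A6, or undergo O→C acyl shift. A4 still needs the same O‑methylation as the chosen route, then removal of trityl and oxidation. A6 itself takes several steps from thiol 1.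
- Comparison: the linear sequence is longer and carries a protecting group. The chosen strategy gives up the connectivity‑fixed ring closure and offers instead a precursor reached in five simple steps, no double‑bond geometry requirement (the cyclising enolate is delocalised) and two‑directional growth.

Alternative 3: ring expansion of a squarate‑derived cyclobutenone.
- Disconnection: O1–C2 of the ring, traced back to the 4‑acyl‑4‑methylcyclobutenone A8, itself derived from dimethyl squarate (A9).
- Forward key step: heating A8 in toluene opens the four‑membered ring at C1–C4 (4π electrocyclic opening) to an acylvinylketene. The ketone oxygen closes onto the ketene carbon (6π oxa‑electrocyclisation) to give the chloroalkyl pyranone A7.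
- For it: the step is thermal, neutral and reagent‑free. Both methoxy groups come from A9, so the 3,4‑dimethoxy pattern is certain. On this point it is stronger than the chosen route. The chloride is a robust handle.
- Against it: the quaternary C4 of A8, bearing methyl and a long acyl group on a strained ring, is the hard part. A direct enolate acylation at C4 would pass through an antiaromatic cyclobutadienolate, so several indirect steps from A9 are needed. The acyl group must rotate inward in the ring opening for the closure to follow. After A7 the chloride must be displaced by a sulfur nucleophile next to the electrophilic pyranone and the sulfur oxidised.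
- Comparison: longer, dearer in starting material, and sulfur chemistry falls at the end on the finished ring. The chosen strategy accepts one methylation whose site selectivity must be watched, and in return avoids strained intermediates and any sulfur nucleophile near the pyranone.

Key step: step 6

Remark on the chemistry (assumption): the enol silane double bonds of 8, 9 and 10 are expected to form without geometric control, and the C2 and C4 centres of 6 and 11 are configurationally labile. All of these carbons end as ring sp2 carbons, so the SMILES of these compounds carry no stereodescriptors and 11 is drawn in its all‑keto form.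

## Route

Step 1
Reactants: 1 11‑mercaptoundecanoic acid (2 equiv)
Product: 2 11,11′‑disulfanediyldiundecanoic acid
Conditions: I2 (1.0 equiv, that is 0.5 per thiol), NaHCO3 (4.4 equiv), H2O/THF, 20 °C; then 1 M HCl, filtration
Reagents that add atoms: none
Why: Iodine oxidation of a thiol to the disulfide joins two molecules of 1 per molecule of I2; the sulfenyl iodide formed from one thiol is captured by the second, NaHCO3 takes up the HI so the carboxyl group is not esterified, and the exact half equivalent of I2 per thiol avoids over‑oxidation at sulfur.

Step 2
Reactants: 2 11,11′‑disulfanediyldiundecanoic acid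
Product: 3 11,11′‑disulfanediyldi(undecanoyl chloride)
Conditions: (COCl)2 (3 equiv), DMF (cat.), CH2Cl2, 0 → 20 °C; evaporation, used crude
Reagents that add atoms: oxalyl chloride, ClC(=O)C(=O)Cl
Why: Acid chloride formation through the Vilsmeier‑type chloroiminium species, which activates only the carboxyl groups; a dialkyl disulfide is not chlorinolysed by this reagent (unlike by Cl2 or SO2Cl2) and all by‑products are gases.

Step 3
Reactants: 4 methyl methoxyacetate (2 equiv); 5 propionyl chloride (1 equiv)
Product: 6 methyl 2‑methoxy‑3‑oxopentanoate (racemic, C2 labile)
Conditions: LiN(iPr)2 (2.0 equiv), THF, −78 °C; then 5, −78 °C, 1 h; aq. NH4Cl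
Reagents that add atoms: none
Why: Crossed Claisen acylation of a lithium ester enolate with an acid chloride; the second equivalent of enolate deprotonates the more acidic β‑keto ester as it forms, which stops double acylation, and the chelated α‑alkoxy enolate is stable at −78 °C.

Step 4
Reactants: 6 methyl 2‑methoxy‑3‑oxopentanoate; 7 chlorotrimethylsilane
Product: 8 methyl 2‑methoxy‑3‑(trimethylsilyloxy)pent‑2‑enoate (mixture of double‑bond isomers)
Conditions: 7 (1.5 equiv), Et3N (1.6 equiv), toluene, 20 °C, 2–3 d; filtration under Ar, distillation
Reagents that add atoms: none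
Why: O‑Silylation of a β‑keto ester with Me3SiCl/Et3N; the C2–H between ketone and ester is the only proton acidic enough for triethylamine, so the ketone oxygen is silylated and the conjugated enol silane results.

Step 5
Reactants: 8 methyl 2‑methoxy‑3‑(trimethylsilyloxy)pent‑2‑enoate; 7 chlorotrimethylsilane
Product: 9 1,2‑dimethoxy‑1,3‑bis(trimethylsilyloxy)penta‑1,3‑diene (mixture of geometric isomers)
Conditions: LiN(iPr)2 (1.2 equiv), THF, −78 °C, 1 h; then 7 (1.4 equiv), −78 → 20 °C; pentane, filtration under Ar, used at once
Reagents that add atoms: none
Why: Kinetic γ‑deprotonation of the β‑silyloxy enoate at the ethyl CH2 gives the extended ester enolate, which is silylated on the ester oxygen; this is the standard two‑stage preparation of 1,3‑bis(silyloxy)‑1,3‑dienes, and the only other protons are on methoxy and silyl methyl groups.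

Step 6
Reactants: 3 11,11′‑disulfanediyldi(undecanoyl chloride) (1 equiv); 9 1,2‑dimethoxy‑1,3‑bis(trimethylsilyloxy)penta‑1,3‑diene (3 equiv)
Product: 11 dimethyl 15,15′‑disulfanediylbis(2‑methoxy‑4‑methyl‑3,5‑dioxopentadecanoate), via bis(silyl ketene acetal) 10 (not isolated)
Conditions: 3 added to 9 and Me3SiOTf (0.5 equiv), CH2Cl2, −78 → 20 °C, 12 h; then 1 M HCl
Reagents that add atoms: none
Why: Me3SiOTf activates each acyl chloride and the diene, a masked 1,3‑dicarbonyl dianion, attacks through its terminal carbon (C4 of the diene) in a Mukaiyama‑type vinylogous Claisen acylation that forms both bonds that become C5–C6 of the rings. The oxocarbenium ion left at C3 of the diene unit gives up its silyl group to chloride as chlorotrimethylsilane, leaving the silyl ketene acetal 10 (the silyl group may move to the neighbouring ketone oxygen), which dilute acid hydrolyses to the methyl ester of 11. The closest known reaction type is the acylation of 1,3‑bis(silyloxy)‑1,3‑dienes with acid chlorides to 3,5‑dioxo esters, run here at both ends of one diacid dichloride. No ring is closed. C2 and C4 of each dioxo ester half become stereocentres, but both lie between two carbonyl groups, epimerise and enolise freely and become sp2 in step 7, so no control is needed. The step needs attack through C4 of the diene and not through C2 or oxygen: C4 is the diene terminus with the largest HOMO coefficient and is only a secondary carbon, whereas C2 is fully substituted, carries the methoxy group and would have to become a quaternary centre, and Lewis‑acid conditions favour C‑ over O‑acylation of enol silanes. Both ends must react: the two acyl chloride carbons are separated by 22 atoms and behave independently, and adding 3 to an excess of 9 keeps the more nucleophilic diene in excess over the first‑formed 10 until both ends are consumed; surplus 9 is hydrolysed to volatile 6 on work‑up. The conditions are non‑basic, non‑reducing and metal‑free, so the S–S bond should not be touched.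

Step 7
Reactants: 11 dimethyl 15,15′‑disulfanediylbis(2‑methoxy‑4‑methyl‑3,5‑dioxopentadecanoate)
Product: 12 6,6′‑[disulfanediylbis(decane‑10,1‑diyl)]bis(4‑hydroxy‑3‑methoxy‑5‑methyl‑2H‑pyran‑2‑one)
Conditions: DBU (5 equiv), toluene, 20 → 60 °C; then 1 M HCl
Reagents that add atoms: none
Why: Base‑mediated enol lactonisation: DBU forms the diketone enolate, whose C5 oxygen attacks the C1 methyl ester in a 6‑exo‑trig acyl substitution with loss of methoxide. The pyranone is held as its stable 4‑oxido salt, which drives the closure and shields the lactone, and DBU does not attack a dialkyl disulfide.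

Step 8
Reactants: 12 6,6′‑[disulfanediylbis(decane‑10,1‑diyl)]bis(4‑hydroxy‑3‑methoxy‑5‑methyl‑2H‑pyran‑2‑one)
Product: 13 lehualide K, 6,6′‑[disulfanediylbis(decane‑10,1‑diyl)]bis(3,4‑dimethoxy‑5‑methyl‑2H‑pyran‑2‑one)
Conditions: Me2SO4 (4 equiv), K2CO3 (6 equiv), acetone, reflux
Reagents that add atoms: dimethyl sulfate, COS(=O)(=O)OC
Why: O‑Methylation of the vinylogous acid with dimethyl sulfate and K2CO3 in acetone, conditions that normally deliver the 4‑methoxy‑2‑pyranone rather than the 2‑methoxy‑4‑pyranone. C3 is blocked against C‑methylation and the disulfide is too weak a nucleophile to be alkylated.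

## Compound list

1 | 11‑mercaptoundecanoic acid | OC(=O)CCCCCCCCCCS | starting material
2 | 11,11′‑disulfanediyldiundecanoic acid | OC(=O)CCCCCCCCCCSSCCCCCCCCCCC(=O)O | intermediate
3 | 11,11′‑disulfanediyldi(undecanoyl chloride) | ClC(=O)CCCCCCCCCCSSCCCCCCCCCCC(Cl)=O | intermediate
4 | methyl methoxyacetate | COCC(=O)OC | starting material
5 | propionyl chloride | CCC(=O)Cl | starting material
6 | methyl 2‑methoxy‑3‑oxopentanoate (racemic) | CCC(=O)C(OC)C(=O)OC | intermediate
7 | chlorotrimethylsilane | C[Si](C)(C)Cl | starting material
8 | methyl 2‑methoxy‑3‑(trimethylsilyloxy)pent‑2‑enoate (E/Z mixture) | CCC(O[Si](C)(C)C)=C(OC)C(=O)OC | intermediate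
9 | 1,2‑dimethoxy‑1,3‑bis(trimethylsilyloxy)penta‑1,3‑diene (mixture of geometric isomers) | CC=C(O[Si](C)(C)C)C(OC)=C(OC)O[Si](C)(C)C | intermediate
10 | 15,15′‑disulfanediylbis[1,2‑dimethoxy‑4‑methyl‑1‑(trimethylsilyloxy)pentadec‑1‑ene‑3,5‑dione], the bis(silyl ketene acetal), not isolated | COC(O[Si](C)(C)C)=C(OC)C(=O)C(C)C(=O)CCCCCCCCCCSSCCCCCCCCCCC(=O)C(C)C(=O)C(OC)=C(OC)O[Si](C)(C)C | intermediate
11 | dimethyl 15,15′‑disulfanediylbis(2‑methoxy‑4‑methyl‑3,5‑dioxopentadecanoate) (keto form, mixture of epimers and tautomers) | COC(=O)C(OC)C(=O)C(C)C(=O)CCCCCCCCCCSSCCCCCCCCCCC(=O)C(C)C(=O)C(OC)C(=O)OC | intermediate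
12 | 6,6′‑[disulfanediylbis(decane‑10,1‑diyl)]bis(4‑hydroxy‑3‑methoxy‑5‑methyl‑2H‑pyran‑2‑one) | COc1c(O)c(C)c(CCCCCCCCCCSSCCCCCCCCCCc2oc(=O)c(OC)c(O)c2C)oc1=O | intermediate
13 | lehualide K | COc1c(C)c(CCCCCCCCCCSSCCCCCCCCCCc2oc(=O)c(OC)c(OC)c2C)oc(=O)c1OC | target

## Step count and risks

Total: 8 steps. Longest linear sequence: 6 steps (steps 3, 4, 5, 6, 7, 8). The sulfur branch (steps 1 and 2) joins at step 6.

**Step 6 (key step).** The most likely failure is incomplete twofold conversion combined with imperfect site selectivity. The terminal carbon of 9 is a methyl‑bearing secondary carbon on a crowded, tetrasubstituted diene, so attack may be slow. The diene can be desilylated by traces of HCl before it reacts. The first‑formed silyl ketene acetal can be acylated again through C2 or oxygen by unreacted acyl chloride. Products that differ at one chain end only would be hard to separate, because the long chain dominates their polarity.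

The fallback gives up two‑directionality and the disulfide at this stage so that a true dianion can be used; it sets out from 1 and 6 and returns at 12. Thiol 1 is S‑tritylated (Ph3COH, CF3CO2H, CH2Cl2) to 11‑(tritylsulfanyl)undecanoic acid F1, which is converted (MeNHOMe·HCl, EDC·HCl, Et3N, CH2Cl2) into N‑methoxy‑N‑methyl‑11‑(tritylsulfanyl)undecanamide F2. The dianion of 6 (LiN(iPr)2, 2.2 equiv per 6, THF, −78 → 0 °C; 2.5 equiv of dianion) is acylated at its γ‑carbon by F2 to give methyl 2‑methoxy‑4‑methyl‑3,5‑dioxo‑15‑(tritylsulfanyl)pentadecanoate F3. DBU closes the ring to 4‑hydroxy‑3‑methoxy‑5‑methyl‑6‑[10‑(tritylsulfanyl)decyl]‑2H‑pyran‑2‑one F4. I2 in CH2Cl2/MeOH then removes the trityl groups of two molecules of F4 oxidatively and forms the S–S bond directly, giving 12. The carbanion is acceptable here only because no disulfide is present. The cost is three extra steps.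

**Step 5.** LiN(iPr)2 may attack silicon instead of removing the γ‑proton, C‑silylation may compete, and the very hydrolysis‑prone diene may be lost or arrive impure, which would then spoil step 6.

The fallback changes both how the diene is made and which diene is used; it sets out from 6 and returns at 11. Ketoester 6 is doubly enolised in one pot without strong base (Et3SiOTf, 2.3 equiv, Et3N, Et2O, 0 → 20 °C) to 1,2‑dimethoxy‑1,3‑bis(triethylsilyloxy)penta‑1,3‑diene F5, which is sturdier and can be purified. F5 is acylated by 3 as in step 6 to give the bis(triethylsilyl ketene acetal) 15,15′‑disulfanediylbis[1,2‑dimethoxy‑4‑methyl‑1‑(triethylsilyloxy)pentadec‑1‑ene‑3,5‑dione] F6, which is not isolated, and aqueous acid hydrolyses it to 11.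

**Step 7.** Ring closure may go through carbon instead of oxygen: the C6 carbanion can attack the ester in a Dieckmann‑type closure to a cyclohexane‑1,3,5‑trione. The closure may also be slow at the hindered α‑methoxy ester, leaving time for cleavage of the diketone by the liberated methoxide.

The fallback turns the ester carbon into a hard electrophile under acidic conditions, where the enol oxygen is the nucleophile; it sets out from 11 and returns at 12. LiOH (THF/H2O, 0 °C), then cold acidification, gives 15,15′‑disulfanediylbis(2‑methoxy‑4‑methyl‑3,5‑dioxopentadecanoic acid) F7. This acid is cyclodehydrated at once with (CF3CO)2O in CH2Cl2 at 0 °C through the mixed anhydride to 12.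

**Step 8.** Methylation of the ambident pyranone anion at the lactone carbonyl oxygen would give 2‑methoxy‑4‑pyranone units, and incomplete twofold methylation would add further mixed products.

The fallback fixes the C4 methyl ether before the ring exists; it sets out from 6 and returns at 13. Ketoester 6 is converted (HC(OMe)3, MeOH, cat. H2SO4) into the enol methyl ether methyl 2,3‑dimethoxypent‑2‑enoate F8. LiN(iPr)2, then 7, gives the mono‑silyl diene 1,2,3‑trimethoxy‑1‑(trimethylsilyloxy)penta‑1,3‑diene F9. This diene is acylated at both ends of 3 (Me3SiOTf cat., CH2Cl2, −78 → 20 °C) to dimethyl 15,15′‑disulfanediylbis(2,3‑dimethoxy‑4‑methyl‑5‑oxopentadec‑2‑enoate) F10. DBU in toluene then closes both rings by attack of the C5 enolate oxygen on the ester and gives 13 directly, with no late methylation. The acidic C4 proton lets the enoate geometry equilibrate through the dienolate, so both double‑bond isomers can cyclise.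

## Further compounds

F1 | step 6 | 11‑(tritylsulfanyl)undecanoic acid | OC(=O)CCCCCCCCCCSC(c1ccccc1)(c1ccccc1)c1ccccc1
F2 | step 6 | N‑methoxy‑N‑methyl‑11‑(tritylsulfanyl)undecanamide | CON(C)C(=O)CCCCCCCCCCSC(c1ccccc1)(c1ccccc1)c1ccccc1
F3 | step 6 | methyl 2‑methoxy‑4‑methyl‑3,5‑dioxo‑15‑(tritylsulfanyl)pentadecanoate | COC(=O)C(OC)C(=O)C(C)C(=O)CCCCCCCCCCSC(c1ccccc1)(c1ccccc1)c1ccccc1
F4 | step 6 | 4‑hydroxy‑3‑methoxy‑5‑methyl‑6‑[10‑(tritylsulfanyl)decyl]‑2H‑pyran‑2‑one | COc1c(O)c(C)c(CCCCCCCCCCSC(c2ccccc2)(c2ccccc2)c2ccccc2)oc1=O
F5 | step 5 | 1,2‑dimethoxy‑1,3‑bis(triethylsilyloxy)penta‑1,3‑diene | CC=C(O[Si](CC)(CC)CC)C(OC)=C(OC)O[Si](CC)(CC)CC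
F6 | step 5 | 15,15′‑disulfanediylbis[1,2‑dimethoxy‑4‑methyl‑1‑(triethylsilyloxy)pentadec‑1‑ene‑3,5‑dione] | COC(O[Si](CC)(CC)CC)=C(OC)C(=O)C(C)C(=O)CCCCCCCCCCSSCCCCCCCCCCC(=O)C(C)C(=O)C(OC)=C(OC)O[Si](CC)(CC)CC
F7 | step 7 | 15,15′‑disulfanediylbis(2‑methoxy‑4‑methyl‑3,5‑dioxopentadecanoic acid) | OC(=O)C(OC)C(=O)C(C)C(=O)CCCCCCCCCCSSCCCCCCCCCCC(=O)C(C)C(=O)C(OC)C(=O)O
F8 | step 8 | methyl 2,3‑dimethoxypent‑2‑enoate | CCC(OC)=C(OC)C(=O)OC
F9 | step 8 | 1,2,3‑trimethoxy‑1‑(trimethylsilyloxy)penta‑1,3‑diene | CC=C(OC)C(OC)=C(OC)O[Si](C)(C)C
F10 | step 8 | dimethyl 15,15′‑disulfanediylbis(2,3‑dimethoxy‑4‑methyl‑5‑oxopentadec‑2‑enoate) | COC(=O)C(OC)=C(OC)C(C)C(=O)CCCCCCCCCCSSCCCCCCCCCCC(=O)C(C)C(OC)=C(OC)C(=O)OC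
A1 | alternative 1 | 6‑[10‑(tert‑butyldimethylsilyloxy)decyl]‑3,4‑dimethoxy‑5‑methyl‑2H‑pyran‑2‑one | COc1c(C)c(CCCCCCCCCCO[Si](C)(C)C(C)(C)C)oc(=O)c1OC
A2 | alternative 1 | (E)‑3‑iodo‑2,3‑dimethoxyprop‑2‑enoic acid | OC(=O)/C(OC)=C(\I)OC
A3 | alternative 1 | tributyl{13‑[(tert‑butyldimethylsilyl)oxy]trideca‑2,3‑dien‑2‑yl}stannane | CC(=C=CCCCCCCCCCO[Si](C)(C)C(C)(C)C)[Sn](CCCC)(CCCC)CCCC
A4 | alternative 2 | 4‑hydroxy‑3‑methoxy‑5‑methyl‑6‑[10‑(tritylsulfanyl)decyl]‑2H‑pyran‑2‑one | COc1c(O)c(C)c(CCCCCCCCCCSC(c2ccccc2)(c2ccccc2)c2ccccc2)oc1=O
A5 | alternative 2 | methyl (Z)‑3‑[(methoxyacetyl)oxy]‑2‑methyl‑13‑(tritylsulfanyl)tridec‑2‑enoate | COCC(=O)O/C(CCCCCCCCCCSC(c1ccccc1)(c1ccccc1)c1ccccc1)=C(/C)C(=O)OC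
A6 | alternative 2 | methyl 2‑methyl‑3‑oxo‑13‑(tritylsulfanyl)tridecanoate | COC(=O)C(C)C(=O)CCCCCCCCCCSC(c1ccccc1)(c1ccccc1)c1ccccc1
A7 | alternative 3 | 6‑(10‑chlorodecyl)‑3,4‑dimethoxy‑5‑methyl‑2H‑pyran‑2‑one | COc1c(C)c(CCCCCCCCCCCl)oc(=O)c1OC
A8 | alternative 3 | 4‑(11‑chloroundecanoyl)‑2,3‑dimethoxy‑4‑methylcyclobut‑2‑en‑1‑one | COC1=C(OC)C(C)(C(=O)CCCCCCCCCCCl)C1=O
A9 | alternative 3 | dimethyl squarate (3,4‑dimethoxycyclobut‑3‑ene‑1,2‑dione) | COC1=C(OC)C(=O)C1=O
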